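**Plan**

- Retrosynthetic cuts, in order: the three O-benzyl groups and the two temporary C3/C3''-CO2Bn groups; then C2''–C3'' and its counterpart C2–C3 (ring C of each flavanone unit) in one operation; then the two CH2–CO2Bn bonds; the C3'–C6'' biaryl bond; finally the aryl O–CH2 ether bonds and the C–I and C–B bonds.
- Enabling feature: C2'' carries the ring oxygen O1'' and the 4-oxygenated phenyl ring (C2 carries O1 and the 4'-methoxyphenylene ring B). With ring C open, each is therefore the CH2 of a 4-alkoxybenzyl aryl ether, a hydride donor towards DDQ. C3''/C3 lie α to the C4''/C4 ketones and become chelating β-keto ester enolates once they carry a temporary CO2Bn group.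
- Forward: both A rings come from the same acetophenone. The ethers, the iodide and the boronate are set up, a Suzuki coupling makes the biaryl bond, a double Claisen condensation adds the two esters, ring C of unit B and ring C of unit A then close in one flask, and hydrogenolysis removes the benzyl groups and esters.
- Stereochemistry: C2 and C2'' both arise in the key step under control of a chiral bisoxazoline complex of Cu(OTf)2. The C3/C3'' ester centres are temporary. No flavanone is exposed to base at any point.

Key step: step 9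

Remark: unit A is the 5-hydroxy-7-methoxyflavanone whose C2 carries ring B (the 4-methoxyphenylene ring); unit B (double-primed locants) is the 6''-aryl flavanone carrying the 4-hydroxyphenyl group.
Remark: the bisoxazoline enantiomer is chosen to deliver the 2S series; a model run on the mono-aroylacetate derived from 3 should confirm the sense of induction.
Remark: the C3 and C3'' ester centres of 12 to 14 are drawn trans to the 2-aryl groups; they are epimerisable and are removed in step 10.

**Step 1**
Reactants: 1 1-(2,6-dihydroxy-4-methoxyphenyl)ethan-1-one; 2 4-(benzyloxy)benzyl chloride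
Product: 3 1-(2-{[4-(benzyloxy)phenyl]methoxy}-6-hydroxy-4-methoxyphenyl)ethan-1-one
Conditions: K2CO3, NaI (cat.), acetone, reflux
Reagents that add atoms: none
Why: Williamson ether synthesis: once one phenol of the doubly chelated 2,6-dihydroxyacetophenone is alkylated, the remaining hydroxyl is held in a hydrogen bond to the carbonyl and reacts much more slowly, so one equivalent of 2 should give the mono-ether that later supplies C2'' and the 4-oxygenated phenyl ring of unit B.

**Step 2**
Reactants: 3 mono-ether from step 1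
Product: 4 1-(6-{[4-(benzyloxy)phenyl]methoxy}-2-hydroxy-3-iodo-4-methoxyphenyl)ethan-1-one
Conditions: BnMe3N·ICl2, NaHCO3, CH2Cl2/MeOH, rt
Reagents that add atoms: benzyltrimethylammonium dichloroiodate, C[N+](C)(C)Cc1ccccc1.Cl[I-]Cl
Why: Electrophilic aromatic iodination directed ortho by the free chelated hydroxyl: the position between OH and OMe is less hindered than the one between OMe and the large benzylic ether, as in the known 3-iodination of 2-hydroxy-4,6-dialkoxyacetophenones, and this places iodine at the future C6''.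

**Step 3**
Reactants: 4 iodophenol from step 2
Product: 5 1-[2-(benzyloxy)-6-{[4-(benzyloxy)phenyl]methoxy}-3-iodo-4-methoxyphenyl]ethan-1-one
Conditions: BnBr, K2CO3, DMF, 60 °C
Reagents that add atoms: benzyl bromide, BrCc1ccccc1
Why: Williamson benzylation of the hindered chelated phenol, which masks the future C5''-OH against DDQ and copper chelation and is removed in the final hydrogenolysis.

**Step 4**
Reactants: 1 1-(2,6-dihydroxy-4-methoxyphenyl)ethan-1-one; 6 (3-bromo-4-methoxyphenyl)methanol
Product: 7 1-{2-[(3-bromo-4-methoxyphenyl)methoxy]-6-hydroxy-4-methoxyphenyl}ethan-1-one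
Conditions: PPh3, DIAD, THF, 0 °C → rt
Reagents that add atoms: none
Why: Mitsunobu etherification of the acidic chelated phenol by the primary benzylic alcohol, mono-selective for the same hydrogen-bonding reason as in step 1, which installs the future C2 and ring B of unit A.

**Step 5**
Reactants: 7 bromo ether from step 4
Product: 8 1-{2-(benzyloxy)-6-[(3-bromo-4-methoxyphenyl)methoxy]-4-methoxyphenyl}ethan-1-one
Conditions: BnBr, K2CO3, DMF, 60 °C
Reagents that add atoms: benzyl bromide, BrCc1ccccc1
Why: Williamson benzylation of the remaining chelated phenol, which masks the future C5-OH until the last step.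

**Step 6**
Reactants: 8 aryl bromide from step 5
Product: 9 1-[2-(benzyloxy)-4-methoxy-6-{[4-methoxy-3-(4,4,5,5-tetramethyl-1,3,2-dioxaborolan-2-yl)phenyl]methoxy}phenyl]ethan-1-one
Conditions: B2pin2, Pd(dppf)Cl2 (3 mol %), KOAc, 1,4-dioxane, 90 °C
Reagents that add atoms: bis(pinacolato)diboron, CC1(C)OB(OC1(C)C)B1OC(C)(C)C(C)(C)O1
Why: Miyaura borylation of the aryl bromide, to which the hindered ketone and the ethers are inert under zerovalent palladium and KOAc.

**Step 7**
Reactants: 5 aryl iodide from step 3; 9 aryl boronate from step 6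
Product: 10 1-[3-(5-{[2-acetyl-3-(benzyloxy)-5-methoxyphenoxy]methyl}-2-methoxyphenyl)-2-(benzyloxy)-6-{[4-(benzyloxy)phenyl]methoxy}-4-methoxyphenyl]ethan-1-one (biaryl diketone)
Conditions: Pd(OAc)2 (5 mol %), SPhos (10 mol %), K3PO4, toluene/H2O, 90 °C
Reagents that add atoms: none
Why: Suzuki–Miyaura coupling forms the C3'–C6'' bond; the bulky electron-rich biarylphosphine suits the tri-ortho-substituted biaryl, and at this stage the molecule has no stereocentre and no base-sensitive group.

**Step 8**
Reactants: 10 biaryl diketone from step 7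
Product: 11 bis(benzyl β-keto ester): compound 10 in which each acetyl group has become C(=O)CH2CO2Bn
Conditions: NaH, (BnO)2CO, THF, reflux; then AcOH
Reagents that add atoms: dibenzyl carbonate, O=C(OCc1ccccc1)OCc1ccccc1
Why: Twofold crossed Claisen condensation of the methyl ketone enolates with dibenzyl carbonate, driven by formation of the stabilised β-keto ester enolates; the benzyl esters are the temporary activating groups for step 9.

**Step 9**
Reactants: 11 bis(benzyl β-keto ester) from step 8
Product: 13 dibenzyl 3,3''-dicarboxylate of the tri-O-benzyl biflavanone (2S,3R,2''S,3''R), via half-closed keto ester 12 (not isolated)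
Conditions: DDQ (2.4 equiv), Cu(OTf)2 (20 mol %), t-Bu-BOX (24 mol %, enantiomer chosen for the configuration of 13), Na2HPO4, 4 Å MS, CH2Cl2, −40 °C → 0 °C
Reagents that add atoms: none
Why: Proposed new method: DDQ should take a hydride from each para-oxygenated benzylic CH2, which is activated both by the 4-alkoxyphenyl ring and by the aryl ether oxygen, to give an (E)-aryloxy benzylic cation (an O-aryl oxocarbenium ion) paired with DDQH−, while Cu(OTf)2 bound to the bisoxazoline holds the neighbouring aroylacetate as a chelated divalent-copper enolate; the enolate carbon (future C3) then adds to the cationic carbon (future C2) and DDQH− takes up the proton. The closest known reaction type is the DDQ-mediated enantioselective cross-dehydrogenative coupling of benzylic or cinnamylic alkyl ethers with a tethered β-keto ester under a chiral bisoxazoline complex of Cu(OTf)2, which closes tetrahydropyran-4-ones; new here are the aryl ether oxygen, the aroylacetate nucleophile and two closures in one flask. Each ring C closes in a 6-(enolendo)-endo-trig mode onto the O1=C2 bond of the cation. C2'' and C2 are each set by the catalyst: the ligand exposes one enolate face and a half-chair transition state with the 2-aryl group pseudo-equatorial relays this to C2, which also sets the temporary C3 and C3'' centres trans, and because the two units are remote the (2S,2''S) isomer should dominate while the minor diastereomers are removable by chromatography. The step needs chemoselective hydride abstraction and C- rather than O-attack of the enolate: only the two reacting CH2 groups carry a para oxygen donor (the plain benzyl ethers and esters do not), the tertiary C2–H of each product ring is deactivated by the adjacent C3 ester and C4 ketone, O-attack would give an acetal that can re-ionise, and the molecular sieves keep water from hydrolysing the cations.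

**Step 10**
Reactants: 13 diester from step 9
Product: 15 CNP0150873.1 (2S,2''S), via bis(β-keto acid) 14 (not isolated)
Conditions: H2 (1 atm), Pd/C (10 wt %), EtOAc/MeOH, rt; then 40 °C
Reagents that add atoms: none
Why: Hydrogenolysis cleaves the three aryl benzyl ethers and both benzyl esters, and the resulting β-keto acids lose CO2 under neutral conditions, which erases the temporary C3 and C3'' centres while C2 and C2'' stay untouched.

**Compound list**

1 | 1-(2,6-dihydroxy-4-methoxyphenyl)ethan-1-one | CC(=O)c1c(O)cc(OC)cc1O | starting material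
2 | 4-(benzyloxy)benzyl chloride | ClCc1ccc(OCc2ccccc2)cc1 | starting material
3 | 1-(2-{[4-(benzyloxy)phenyl]methoxy}-6-hydroxy-4-methoxyphenyl)ethan-1-one | CC(=O)c1c(O)cc(OC)cc1OCc1ccc(OCc2ccccc2)cc1 | intermediate
4 | 1-(6-{[4-(benzyloxy)phenyl]methoxy}-2-hydroxy-3-iodo-4-methoxyphenyl)ethan-1-one | CC(=O)c1c(O)c(I)c(OC)cc1OCc1ccc(OCc2ccccc2)cc1 | intermediate
5 | 1-[2-(benzyloxy)-6-{[4-(benzyloxy)phenyl]methoxy}-3-iodo-4-methoxyphenyl]ethan-1-one | CC(=O)c1c(OCc2ccccc2)c(I)c(OC)cc1OCc1ccc(OCc2ccccc2)cc1 | intermediate
6 | (3-bromo-4-methoxyphenyl)methanol | OCc1ccc(OC)c(Br)c1 | starting material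
7 | 1-{2-[(3-bromo-4-methoxyphenyl)methoxy]-6-hydroxy-4-methoxyphenyl}ethan-1-one | CC(=O)c1c(O)cc(OC)cc1OCc1ccc(OC)c(Br)c1 | intermediate
8 | 1-{2-(benzyloxy)-6-[(3-bromo-4-methoxyphenyl)methoxy]-4-methoxyphenyl}ethan-1-one | CC(=O)c1c(OCc2ccccc2)cc(OC)cc1OCc1ccc(OC)c(Br)c1 | intermediate
9 | 1-[2-(benzyloxy)-4-methoxy-6-{[4-methoxy-3-(4,4,5,5-tetramethyl-1,3,2-dioxaborolan-2-yl)phenyl]methoxy}phenyl]ethan-1-one | CC(=O)c1c(OCc2ccccc2)cc(OC)cc1OCc1ccc(OC)c(B2OC(C)(C)C(C)(C)O2)c1 | intermediate
10 | 1-[3-(5-{[2-acetyl-3-(benzyloxy)-5-methoxyphenoxy]methyl}-2-methoxyphenyl)-2-(benzyloxy)-6-{[4-(benzyloxy)phenyl]methoxy}-4-methoxyphenyl]ethan-1-one | CC(=O)c1c(OCc2ccccc2)cc(OC)cc1OCc1ccc(OC)c(-c2c(OC)cc(OCc3ccc(OCc4ccccc4)cc3)c(C(C)=O)c2OCc2ccccc2)c1 | intermediate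
11 | bis(benzyl β-keto ester): compound 10 with each acetyl group converted to C(=O)CH2CO2Bn | O=C(CC(=O)OCc1ccccc1)c1c(OCc2ccccc2)cc(OC)cc1OCc1ccc(OC)c(-c2c(OC)cc(OCc3ccc(OCc4ccccc4)cc3)c(C(=O)CC(=O)OCc3ccccc3)c2OCc2ccccc2)c1 | intermediate
12 | half-closed keto ester: unit B closed as the benzyl (2''S,3''R)-flavanone-3''-carboxylate, unit A still the open benzyl aroylacetate ether (unit B is expected to close first because its benzylic ring is unhindered) | O=C(CC(=O)OCc1ccccc1)c1c(OCc2ccccc2)cc(OC)cc1OCc1ccc(OC)c(-c2c(OC)cc3c(c2OCc2ccccc2)C(=O)[C@H](C(=O)OCc2ccccc2)[C@@H](c2ccc(OCc4ccccc4)cc2)O3)c1 | intermediate (not isolated)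
13 | dibenzyl (2S,3R,2''S,3''R)-3,3''-dicarboxylate of the 5,5'',4'''-tri-O-benzyl ether of 15 (trans CO2Bn at C3 and C3'') | COc1cc(OCc6ccccc6)c2c(c1)O[C@H](c1ccc(OC)c(-c3c(OC)cc4c(c3OCc3ccccc3)C(=O)[C@H](C(=O)OCc3ccccc3)[C@@H](c3ccc(OCc5ccccc5)cc3)O4)c1)[C@@H](C(=O)OCc1ccccc1)C2=O | intermediate
14 | (2S,3R,2''S,3''R)-3,3''-dicarboxylic acid of 15 (bis(β-keto acid)) | COc1cc(O)c2c(c1)O[C@H](c1ccc(OC)c(-c3c(OC)cc4c(c3O)C(=O)[C@H](C(O)=O)[C@@H](c3ccc(O)cc3)O4)c1)[C@@H](C(O)=O)C2=O | intermediate (not isolated)
15 | (2S)-5-hydroxy-2-{3-[(2S)-5-hydroxy-2-(4-hydroxyphenyl)-7-methoxy-4-oxo-3,4-dihydro-2H-chromen-6-yl]-4-methoxyphenyl}-7-methoxy-2,3-dihydro-4H-chromen-4-one (CNP0150873.1) | COc1cc(O)c2c(c1)O[C@H](c1ccc(OC)c(-c3c(OC)cc4c(c3O)C(=O)C[C@@H](c3ccc(O)cc3)O4)c1)CC2=O | target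

**Totals**

Total steps: 10. Longest linear sequence: 7 steps (steps 1, 2, 3, 7, 8, 9, 10).

**Steps most likely to fail**

Step 9 (bears the label). Hydride abstraction at the aryloxy-substituted benzylic carbons may be too slow, face selectivity in the enolate–cation union may be poor, or reversible opening of the β-keto ester rings may erode C2 and C2''. The fallback uses known chemistry only: base-free, divalent-palladium-catalysed asymmetric conjugate addition of arylboronic acids to chromones, which makes each C2–aryl bond instead of each C2–C3 bond. It sets out from 5 and 1 and comes back to the route at 15. DDQ in wet CH2Cl2 cleaves the 4-(benzyloxy)benzyl ether of 5 to the iodophenol ketone F1. DMF dimethyl acetal converts this to the enaminone F2, and HCl closes it to the 6-iodochromone F3. A Suzuki coupling with (5-chloro-2-methoxyphenyl)boronic acid (Pd(PPh3)4, K2CO3, DME/H2O; no stereocentre is present yet) gives the biaryl chromone F4. Addition of 4-(benzyloxy)phenylboronic acid under Pd(OCOCF3)2 and the t-BuPyOX enantiomer that gives the 2S series (NH4PF6, H2O, ClCH2CH2Cl, 60 °C) sets C2'' in the chloro flavanone F5. Miyaura borylation of the aryl chloride (Pd2(dba)3, XPhos, B2pin2, KOAc, which is too weak a base to open the flavanone) gives the flavanone boronate F6. In parallel, 1 is monobenzylated (BnBr, K2CO3) to the phenol F7, taken through the enaminone F8 and closed with HCl to the chromone F9. A second conjugate addition under the same palladium catalyst, of F6 to F9, sets C2 and gives the tri-O-benzyl biflavanone F10. Hydrogenolysis as in step 10 then gives 15.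

Step 10. Hydrogenolytic opening of the benzylic C2–O1 and C2''–O1'' bonds may compete with debenzylation, or C2 and C2'' may lose configuration by reversible ring opening of the β-keto acids before they decarboxylate. The fallback is a non-reductive, Lewis-acid debenzylation. It sets out from 13 and comes back at 15. BCl3 with pentamethylbenzene as cation scavenger (CH2Cl2, −78 °C) cleaves the three aryl benzyl ethers and both benzyl esters, and the acids 14 decarboxylate on warming during work-up. No new compound is made.

Step 7. Transmetalation at the doubly ortho-substituted arylpalladium intermediate may be slow, so that protodeboronation of the valuable boronate 9 outruns coupling. The fallback builds the biaryl first with a small boronic acid and forms the ether afterwards. It sets out from 5 and comes back at 10. Suzuki coupling of 5 with commercial (5-formyl-2-methoxyphenyl)boronic acid, used in excess, gives the biaryl aldehyde F11. NaBH4 at 0 °C, which leaves the hindered aryl methyl ketone alone, gives the biaryl benzylic alcohol F12. Mitsunobu etherification of F12 with the phenol F7 (made from 1 as in the first fallback) gives 10.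

**Further compounds**

F1 | step 9 | 1-[2-(benzyloxy)-6-hydroxy-3-iodo-4-methoxyphenyl]ethan-1-one | CC(=O)c1c(O)cc(OC)c(I)c1OCc1ccccc1
F2 | step 9 | (E)-1-[2-(benzyloxy)-6-hydroxy-3-iodo-4-methoxyphenyl]-3-(dimethylamino)prop-2-en-1-one | CN(C)/C=C/C(=O)c1c(O)cc(OC)c(I)c1OCc1ccccc1
F3 | step 9 | 5-(benzyloxy)-6-iodo-7-methoxy-4H-chromen-4-one | COc1cc2occc(=O)c2c(OCc2ccccc2)c1I
F4 | step 9 | 5-(benzyloxy)-6-(5-chloro-2-methoxyphenyl)-7-methoxy-4H-chromen-4-one | COc1cc2occc(=O)c2c(OCc2ccccc2)c1-c1cc(Cl)ccc1OC
F5 | step 9 | (2S)-5-(benzyloxy)-2-[4-(benzyloxy)phenyl]-6-(5-chloro-2-methoxyphenyl)-7-methoxy-2,3-dihydro-4H-chromen-4-one | COc1cc2c(c(OCc3ccccc3)c1-c1cc(Cl)ccc1OC)C(=O)C[C@@H](c1ccc(OCc3ccccc3)cc1)O2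
F6 | step 9 | (2S)-5-(benzyloxy)-2-[4-(benzyloxy)phenyl]-7-methoxy-6-[2-methoxy-5-(4,4,5,5-tetramethyl-1,3,2-dioxaborolan-2-yl)phenyl]-2,3-dihydro-4H-chromen-4-one | COc1cc2c(c(OCc3ccccc3)c1-c1cc(B3OC(C)(C)C(C)(C)O3)ccc1OC)C(=O)C[C@@H](c1ccc(OCc3ccccc3)cc1)O2
F7 | step 9 | 1-[2-(benzyloxy)-6-hydroxy-4-methoxyphenyl]ethan-1-one | CC(=O)c1c(O)cc(OC)cc1OCc1ccccc1
F8 | step 9 | (E)-1-[2-(benzyloxy)-6-hydroxy-4-methoxyphenyl]-3-(dimethylamino)prop-2-en-1-one | CN(C)/C=C/C(=O)c1c(O)cc(OC)cc1OCc1ccccc1
F9 | step 9 | 5-(benzyloxy)-7-methoxy-4H-chromen-4-one | COc1cc(OCc2ccccc2)c2c(c1)occc2=O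
F10 | step 9 | (2S,2''S)-5,5'',4'''-tri-O-benzyl ether of 15 | COc1cc(OCc6ccccc6)c2c(c1)O[C@H](c1ccc(OC)c(-c3c(OC)cc4c(c3OCc3ccccc3)C(=O)C[C@@H](c3ccc(OCc5ccccc5)cc3)O4)c1)CC2=O
F0 | step 10 | none | none
F11 | step 7 | 3-[3-acetyl-2-(benzyloxy)-4-{[4-(benzyloxy)phenyl]methoxy}-6-methoxyphenyl]-4-methoxybenzaldehyde | O=Cc1ccc(OC)c(-c2c(OC)cc(OCc3ccc(OCc4ccccc4)cc3)c(C(C)=O)c2OCc2ccccc2)c1
F12 | step 7 | 1-[2-(benzyloxy)-6-{[4-(benzyloxy)phenyl]methoxy}-3-[5-(hydroxymethyl)-2-methoxyphenyl]-4-methoxyphenyl]ethan-1-one | OCc1ccc(OC)c(-c2c(OC)cc(OCc3ccc(OCc4ccccc4)cc3)c(C(C)=O)c2OCc2ccccc2)c1
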